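**Strategy.** Ring C (C8, C9, C11, C12, C13, C14) is opened across C8–C9 and C13–C14, which face each other through C11–C12: a retro-[4+2]. The key step is an intramolecular Diels–Alder reaction in which a Z-dienylsilane on C10 adds to a 2-(2-bromoallyl) enone tethered through C5–C6–C7. On a preformed lactone-bridged ring A it closes ring C and a six-membered ring B at once and sets C9 and the quaternary C8. Afterwards silicon becomes the C11 oxygen, the surplus ring-B carbonyl carbon C7 is turned by Wolff ring contraction into the C6 carboxyl, and the bromoallyl arm closes ring D by radical cyclization.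

Key step: step 11

Remark on numbering: atoms carry gibberellin numbers throughout (ring A C1–C5/C10, C18 methyl, C19 lactone carbonyl, C7 carboxyl carbon, C17 exocyclic methylene); "β" is the face of the C18 methyl, "α" the face of the lactone bridge.

Assumption: the sense of induction of the chiral dioxirane in step 2 is assigned by analogy with 1-substituted cyclohexenes, which makes the L-fructose-derived ketone the matched one; if the sense is the reverse, the D-fructose-derived ketone is used.

**Step 1**
Reactants: 1 isochroman-1-one (3,4-dihydroisocoumarin)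
Product: 2 rac-8a-methyl-3,4,6,8a-tetrahydro-1H-isochromen-1-one (δ-lactone with C4 quaternary methyl, C2=C3 and C5=C10 olefins)
Conditions: K, t-BuOH (1 equiv), NH3(l)/THF, −78 °C; then MeI, −78 °C → rt
Reagents that add atoms: iodomethane, CI
Why: Birch reductive alkylation: the benzoate-type lactone is reduced to the 1,4-dihydro dienolate, which is C-methylated at the carbon α to the carbonyl to give the quaternary C4 (racemic).

**Step 2**
Reactants: 2 rac-δ-lactone diene
Product: 3 4a,5-epoxy-8a-methyl-3,4,4a,5,6,8a-hexahydro-1H-isochromen-1-one, single enantiomer, epoxide oxygen anti to the methyl (5α,10α-epoxide)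
Conditions: 1,2:4,5-di-O-isopropylidene-β-L-erythro-2,3-hexodiulo-2,6-pyranose (0.3 equiv), Oxone (about 0.6 equiv), K2CO3 buffer (pH 10.5), Bu4NHSO4, MeCN–dimethoxymethane–H2O, 0 °C, stopped near half conversion
Reagents that add atoms: potassium peroxymonosulfate (Oxone), [K+].OOS(=O)(=O)[O-]
Why: Shi epoxidation run as a kinetic resolution: the chiral dioxirane attacks the electron-rich trisubstituted C5=C10 olefin (the cis-disubstituted C2=C3 olefin is a poor substrate) of the matched enantiomer on the face anti to the angular methyl, which sets the absolute configuration at C4 and puts the epoxide oxygen on the C19 face.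

**Step 3**
Reactants: 3 epoxy δ-lactone
Product: 4 cis-8a-methyl-3,4,4a,8a-tetrahydro-1H-isochromene-1,5(6H)-dione (C10 ketone, 5β-H cis to the methyl, C2=C3 olefin retained)
Conditions: BF3·OEt2, CH2Cl2, −40 → 0 °C
Reagents that add atoms: none
Why: Meinwald rearrangement: the Lewis acid opens the epoxide at tertiary C5 and the C10 hydrogen migrates suprafacially to C5 on the face opposite the leaving oxygen, giving the C10 ketone with 5β-H, as ring-fusion epoxides give cis-fused ketones.

**Step 4**
Reactants: 4 keto δ-lactone
Product: 6 5-ethynyl-8-(2-hydroxyethyl)-1-methyl-6-oxabicyclo[3.2.1]oct-2-en-7-one (19,10-γ-lactone; C10 ethynyl; 5β-H; C6–C7 as CH2CH2OH; C2=C3 olefin), via C10 alkoxide 5 (not isolated)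
Conditions: HC≡CMgBr, CeCl3, THF, −78 → 0 °C; aq. NH4Cl
Reagents that add atoms: ethynylmagnesium bromide, C#C[Mg]Br
Why: Non-basic organocerium 1,2-addition (no enolization of the β,γ-unsaturated ketone) should go by equatorial attack on the chair with C19 axial (Curtin–Hammett: the other chair has an axial methyl on one face of the carbonyl and the axial C6 methylene on the other), so the alkoxide lies on the C19 face and translactonizes to the bridged γ-lactone, freeing the C7 alcohol and locking C5.

**Step 5**
Reactants: 6 ethynyl lactone alcohol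
Product: 7 10-(but-3-en-1-ynyl) lactone alcohol (C9≡C11–C12=C13)
Conditions: vinyl bromide (1 M in THF), Pd(PPh3)2Cl2 (3 mol%), CuI (6 mol%), i-Pr2NH, THF, rt
Reagents that add atoms: vinyl bromide, C=CBr
Why: Sonogashira coupling of the terminal alkyne installs C12 and C13 under mild amine conditions that leave the lactone, the free alcohol and the ring olefin untouched.

**Step 6**
Reactants: 7 enyne lactone alcohol
Product: 8 dienylsilane lactone alcohol (C9H=C11(SiMe2Bn)–C12H=C13H2 with C10 and the vinyl group cis across C9=C11)
Conditions: BnMe2SiH (1.1 equiv), Pt2[(CH2=CHSiMe2)2O]3 (1 mol%, zerovalent platinum), P(t-Bu)3 (2 mol%), THF, rt → 40 °C; mild aqueous acid work-up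
Reagents that add atoms: benzyldimethylsilane, C[SiH](C)Cc1ccccc1
Why: Platinum-catalysed hydrosilylation is a syn addition selective for alkynes over alkenes and places silicon on the alkyne carbon remote from the quaternary propargylic centre, so C10 and the vinyl group end up cis (the Z-diene needed in step 11) and silicon marks C11 as a masked ketone.

**Step 7**
Reactants: 8 dienylsilane lactone alcohol
Product: 9 dienylsilane lactone aldehyde (C7 aldehyde)
Conditions: Dess–Martin periodinane, NaHCO3, CH2Cl2, 0 °C → rt
Reagents that add atoms: none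
Why: Buffered Dess–Martin oxidation converts the primary alcohol into the aldehyde without touching the vinylsilane, the diene or the lactone.

**Step 8**
Reactants: 10 2,3-dibromopropene
Product: 11 2-bromopent-1-en-4-yne
Conditions: HC≡CMgBr (0.5 M in THF), CuBr (5 mol%), THF, 0 °C → rt
Reagents that add atoms: ethynylmagnesium bromide, C#C[Mg]Br
Why: Copper-catalysed substitution of the allylic bromide by the alkynyl Grignard reagent leaves the vinylic bromide intact.

**Step 9**
Reactants: 11 2-bromopent-1-en-4-yne
Product: 12 2,4-dibromopenta-1,4-diene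
Conditions: B-bromo-9-borabicyclo[3.3.1]nonane, CH2Cl2, 0 °C; then AcOH
Reagents that add atoms: B-bromo-9-borabicyclo[3.3.1]nonane, BrB1C2CCCC1CCC2
Why: Bromoboration of the terminal alkyne (bromine to the internal carbon) followed by protonolysis of the C–B bond is a Markovnikov hydrobromination giving the 2-bromo-1-alkene; the existing vinyl bromide does not react.

**Step 10**
Reactants: 9 dienylsilane lactone aldehyde; 12 2,4-dibromopenta-1,4-diene (3 equiv)
Product: 13 allylic alcohol (C7 carbinol, both epimers; C8(=C14H2) carrying the 2-bromoallyl group C15–C16(Br)=C17)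
Conditions: CrCl2 (6 equiv), NiCl2 (2 mol%), DMF, rt
Reagents that add atoms: none
Why: Nozaki–Hiyama–Kishi coupling adds one vinyl bromide terminus of the symmetrical dibromide (used in excess) chemoselectively to the aldehyde in the presence of the lactone and the vinylsilane; the C7 configuration is irrelevant because it is oxidized next.

**Step 11**
Reactants: 13 allylic alcohol
Product: 15 tetracyclic ketone (lactone-bridged ring A, six-membered ring B with C7 ketone, ring C cyclohexene with C11 silyl and C11=C12 olefin, C8 2-bromoallyl β, 9β-H), via enone 14 (not isolated)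
Conditions: Dess–Martin periodinane, NaHCO3, CH2Cl2, 0 °C; filter; then toluene, BHT (cat.), 150 °C, sealed tube
Reagents that add atoms: none
Why: Oxidation unmasks the α-methylene ketone, which undergoes a concerted, asynchronous intramolecular [4+2] cycloaddition with the 2-silyl diene (the C13–C14 bond leads); the closest known type is the thermal intramolecular Diels–Alder reaction of 1,7,9-decatrien-3-ones bearing Z-dienes. Ring C is closed by the cycloaddition itself (both new bonds, six-membered) and ring B is closed in the fused mode through the C8–C9 bond over the four-atom tether C10–C5–C6–C7. Because C10 is the inside (Z) substituent of the diene, only the cis B/C fusion is geometrically possible, which puts H9 and C15 on the same face. The face is set by the chair-like tether, which must be trans-fused to the rigid lactone-bridged ring A (C5 and C10 already fixed): C11 is then equatorial, H9 axial on the β face, and C14 axial on the face of the lactone oxygen, which is the natural C8/C9 pair. The step needs π-facial selectivity and reactivity of a hindered Z-diene: the tether geometry secures the former, the bulky 2-silyl group (which favours the s-cis diene) and the enone activation support the latter. The regiochemistry is enforced by the tether and the C2=C3 and vinyl bromide olefins are spectators.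

**Step 12**
Reactants: 15 tetracyclic ketone
Product: 17 α-diazoketone (C6 diazo, C7 ketone), via trifluoroacetyl ketone 16 (not isolated)
Conditions: LiHMDS, THF, −78 °C; CF3CO2CH2CF3; then MsN3, Et3N, H2O, MeCN, rt
Reagents that add atoms: methanesulfonyl azide, CS(=O)(=O)N=[N+]=[N-]
Why: Detrifluoroacetylative diazo transfer (Regitz type): the ketone can enolize only toward C6 because C8 is quaternary, so activation and diazo transfer are regiospecific.

**Step 13**
Reactants: 17 α-diazoketone
Product: 20 ring-contracted 2-(trimethylsilyl)ethyl ester (five-membered ring B, C6 ester β), via ketene 18 (not isolated), via 6-epi ester 19 (not isolated)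
Conditions: hν (Hg lamp, Pyrex), Me3SiCH2CH2OH, THF, 0 °C; then t-BuOK (0.3 equiv), t-BuOH–THF, rt
Reagents that add atoms: 2-(trimethylsilyl)ethanol, C[Si](C)(C)CCO
Why: Photochemical Wolff rearrangement: the quaternary C8 migrates with retention from C7 to C6 and the ketene is trapped by the alcohol; the base then equilibrates C6 to the ester trans to the C4–C5 bond, expected to be the more stable (natural 6β) epimer.

**Step 14**
Reactants: 20 2-(trimethylsilyl)ethyl ester
Product: 22 keto acid (C11 ketone, free C7 carboxylic acid), via silanol acid 21 (not isolated)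
Conditions: Bu4NF, THF, 0 °C → rt; then KHCO3, H2O2 (30%), MeOH, rt; acidify to pH 3
Reagents that add atoms: hydrogen peroxide, OO
Why: Tamao–Fleming oxidation: fluoride removes the benzyl group from silicon (and cleaves the silylethyl ester by β-elimination), and peroxide then oxidizes the C–Si bond with retention to the enol, which gives the C11 ketone under weakly basic conditions that spare the β-acyloxy ketone.

**Step 15**
Reactants: 22 keto acid
Product: 23 enone acid (C11 ketone, C12=C13 olefin)
Conditions: IBX (2.5 equiv), DMSO–toluene, 70 °C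
Reagents that add atoms: none
Why: IBX dehydrogenation of the ketone can only occur toward C12–C13 because the other α-carbon (C9) has no β-hydrogen (C8 and C10 are quaternary), and it avoids base, which would expel the lactone from the β-acyloxy ketone.

**Step 16**
Reactants: 23 enone acid
Product: 24 2β,3β-diol enone acid
Conditions: OsO4 (5 mol%), N-methylmorpholine N-oxide (1.2 equiv), acetone–H2O, 0 °C → rt
Reagents that add atoms: N-methylmorpholine N-oxide, C[N+]1([O-])CCOCC1; water, O
Why: Upjohn dihydroxylation: the isolated C2=C3 olefin reacts ahead of the electron-poor enone and vinyl bromide, and osmium adds syn from the β face, opposite the lactone bridge that blocks the α face, setting C2 and C3.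

**Step 17**
Reactants: 24 diol enone acid
Product: 25 11-oxo gibberellin (ring D closed, C16 exocyclic methylene, 13-H)
Conditions: Bu3SnH (1.5 equiv, slow addition), AIBN (0.2 equiv), benzene (0.01 M), 80 °C; KF work-up
Reagents that add atoms: none
Why: Vinyl radical cyclization: the C16 radical from the bromide adds 5-exo to the enone β-carbon C13 from the only face it can reach (that of C15), closing the bicyclo[3.2.1]octane with the exocyclic methylene in place, and the α-keto radical at C12 is reduced by the stannane.

**Step 18**
Reactants: 25 11-oxo gibberellin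
Product: 26 target, CNP0322347.1 (2β,3β,11β-trihydroxy-19,10-lactone 7-acid)
Conditions: NaBH4 (excess), CeCl3·7H2O, MeOH, −40 → 0 °C; aq. citric acid
Reagents that add atoms: none
Why: Luche reduction: the C15–C16 bridge shields the top face of the C11 carbonyl as two syn-axial groups do in an 11-oxo steroid, so hydride arrives equatorially and gives the axial 11β-alcohol, while the weakly basic conditions spare the lactone.

**Compound list**

1 | isochroman-1-one | O=C1OCCc2ccccc12 | starting material
2 | rac-8a-methyl-3,4,6,8a-tetrahydro-1H-isochromen-1-one | CC12C=CCC=C1CCOC2=O | intermediate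
3 | epoxy δ-lactone (5α,10α-epoxide, oxygen anti to methyl) | O1[C@H]2CC=C[C@@](C)(C(=O)OCC3)[C@@]123 | intermediate
4 | cis-fused keto δ-lactone (C10 ketone, 5β-H) | O=C1CC=C[C@@](C)(C(=O)OCC2)[C@H]12 | intermediate
5 | C10 tertiary alkoxide of the ethynyl adduct (δ-lactone intact) | C#C[C@]1([O-])CC=C[C@@](C)(C(=O)OCC2)[C@H]12 | intermediate (not isolated)
6 | 5-ethynyl-8-(2-hydroxyethyl)-1-methyl-6-oxabicyclo[3.2.1]oct-2-en-7-one | C#C[C@@]12CC=C[C@@](C)(C(=O)O1)[C@H]2CCO | intermediate
7 | enyne lactone alcohol | C=CC#C[C@@]12CC=C[C@@](C)(C(=O)O1)[C@H]2CCO | intermediate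
8 | dienylsilane lactone alcohol (C10 cis to vinyl) | C=C/C([Si](C)(C)Cc3ccccc3)=C\[C@@]12CC=C[C@@](C)(C(=O)O1)[C@H]2CCO | intermediate
9 | dienylsilane lactone aldehyde | C=C/C([Si](C)(C)Cc3ccccc3)=C\[C@@]12CC=C[C@@](C)(C(=O)O1)[C@H]2CC=O | intermediate
10 | 2,3-dibromopropene | C=C(Br)CBr | starting material
11 | 2-bromopent-1-en-4-yne | C=C(Br)CC#C | intermediate
12 | 2,4-dibromopenta-1,4-diene | C=C(Br)CC(Br)=C | intermediate
13 | allylic alcohol (C7 epimers) | C=C/C([Si](C)(C)Cc3ccccc3)=C\[C@@]12CC=C[C@@](C)(C(=O)O1)[C@H]2CC(O)C(=C)CC(Br)=C | intermediate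
14 | enone (Diels–Alder precursor) | C=C/C([Si](C)(C)Cc3ccccc3)=C\[C@@]12CC=C[C@@](C)(C(=O)O1)[C@H]2CC(=O)C(=C)CC(Br)=C | intermediate (not isolated)
15 | tetracyclic ketone (Diels–Alder adduct) | C=C(Br)C[C@]23CCC=C([Si](C)(C)Cc4ccccc4)[C@H]2[C@@]12CC=C[C@@](C)(C(=O)O1)[C@H]2CC3=O | intermediate
16 | C6 trifluoroacetyl ketone | C=C(Br)C[C@]23CCC=C([Si](C)(C)Cc4ccccc4)[C@H]2[C@@]12CC=C[C@@](C)(C(=O)O1)[C@H]2C(C(=O)C(F)(F)F)C3=O | intermediate (not isolated)
17 | α-diazoketone | C=C(Br)C[C@]23CCC=C([Si](C)(C)Cc4ccccc4)[C@H]2[C@@]12CC=C[C@@](C)(C(=O)O1)[C@H]2C(=[N+]=[N-])C3=O | intermediate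
18 | ring-contracted ketene | C=C(Br)C[C@]23CCC=C([Si](C)(C)Cc4ccccc4)[C@H]2[C@@]12CC=C[C@@](C)(C(=O)O1)[C@H]2C3=C=O | intermediate (not isolated)
19 | 6-epi 2-(trimethylsilyl)ethyl ester | C=C(Br)C[C@]23CCC=C([Si](C)(C)Cc4ccccc4)[C@H]2[C@@]12CC=C[C@@](C)(C(=O)O1)[C@H]2[C@H]3C(=O)OCC[Si](C)(C)C | intermediate (not isolated)
20 | 2-(trimethylsilyl)ethyl ester (6β) | C=C(Br)C[C@]23CCC=C([Si](C)(C)Cc4ccccc4)[C@H]2[C@@]12CC=C[C@@](C)(C(=O)O1)[C@H]2[C@@H]3C(=O)OCC[Si](C)(C)C | intermediate
21 | silanol acid | C=C(Br)C[C@]23CCC=C([Si](C)(C)O)[C@H]2[C@@]12CC=C[C@@](C)(C(=O)O1)[C@H]2[C@@H]3C(=O)O | intermediate (not isolated)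
22 | keto acid (C11 ketone) | C=C(Br)C[C@]23CCCC(=O)[C@H]2[C@@]12CC=C[C@@](C)(C(=O)O1)[C@H]2[C@@H]3C(=O)O | intermediate
23 | enone acid | C=C(Br)C[C@]23CC=CC(=O)[C@H]2[C@@]12CC=C[C@@](C)(C(=O)O1)[C@H]2[C@@H]3C(=O)O | intermediate
24 | 2β,3β-diol enone acid | C=C(Br)C[C@]23CC=CC(=O)[C@H]2[C@@]12C[C@H](O)[C@H](O)[C@@](C)(C(=O)O1)[C@H]2[C@@H]3C(=O)O | intermediate
25 | 11-oxo gibberellin | C=C1C[C@]23C[C@H]1CC(=O)[C@H]2[C@@]12C[C@H](O)[C@H](O)[C@@](C)(C(=O)O1)[C@H]2[C@@H]3C(=O)O | intermediate
26 | CNP0322347.1 | C=C1C[C@]23C[C@H]1C[C@H](O)[C@H]2[C@@]12C[C@H](O)[C@H](O)[C@@](C)(C(=O)O1)[C@H]2[C@@H]3C(=O)O | target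

**Total step count:** 18. **Longest linear sequence:** 16 steps (steps 1–7 and 10–18).

**Steps most likely to fail**

Step 11 (key cycloaddition). The Z-diene must reach an s-cis geometry with the fully substituted C10 on its inside, so the cycloaddition may be too slow; the α-methylene ketone could then polymerize, or the reaction could leak through a boat-like tether to the C8/C9 diastereomer. Fallback: the two bonds are formed stepwise and cationically instead of in a concerted thermal process. It sets out from enone 14, generated from 13 as in step 11. Treatment with 1,2-bis(trimethylsilyloxy)ethane and Me3SiOTf in CH2Cl2 at −78 °C forms the 2-vinyl-1,3-dioxolanium ion in situ (ionic Diels–Alder reaction). This allyl cation attacks the diene terminus C13 without needing an s-cis diene, and the resulting allyl cation closes onto the enol ether at C9 through the same chair tether, giving the ethylene ketal of the adduct F1. Hydrolysis with pyridinium p-toluenesulfonate in wet acetone returns to the route at ketone 15.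

Step 4 (alkynylation and translactonization). Attack on the wrong face of the flexible cis-fused keto lactone, epimerization at C5 or migration of the C2=C3 olefin into conjugation would give material that cannot form the 19,10-lactone. Fallback: ring A is locked as a bridged iodolactone before the ketone is made, so that addition can only come from the exo face. It sets out from epoxide 3. LiOH opens the δ-lactone, and I2/NaHCO3 then lactonizes the carboxylate onto the C2=C3 olefin to give the 19,2-iodolactone epoxy alcohol F2. The alcohol is silylated (t-BuMe2SiCl, imidazole) to the silyl ether F3, and BF3·OEt2 rearranges the epoxide to the locked C10 ketone F4 (5β-H, C6 chain equatorial). HC≡CMgBr/CeCl3 adds anti to the lactone bridge, as with bicyclo[3.2.1]octan-3-ones, to give the ethynyl carbinol F5. Zn/AcOH eliminates the iodolactone, restoring the C2=C3 olefin and the acid, which lactonizes onto the axial C10 hydroxyl to give the silyl ether of the ethynyl lactone F6. Bu4NF removes the silyl group and the route is rejoined at 6.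

Step 2 (kinetic resolution). A low selectivity factor, or erosion of enantiomeric purity near half conversion, would pass material of insufficient optical purity into every later step. Fallback: the quaternary centre is set with a chiral auxiliary instead. It sets out from 1. AlMe3-mediated opening with (R)-2-(methoxymethyl)pyrrolidine (or its enantiomer, whichever gives the required sense) gives the hydroxy amide F7, which is silylated to the silyl ether F8. Birch reduction–methylation (K, t-BuOH, NH3; MeI) of this chiral benzamide gives the diene amide F9 as one diastereomer. Aqueous HCl in THF removes the silyl group and lactonizes with loss of the auxiliary to the single enantiomer of the δ-lactone diene F10. Epoxidation with m-chloroperbenzoic acid anti to the angular methyl rejoins the route at 3.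

**Further compounds**

F1 | step 11 | ethylene ketal of tetracyclic ketone 15 | C=C(Br)C[C@]23CCC=C([Si](C)(C)Cc4ccccc4)[C@H]2[C@@]12CC=C[C@@](C)(C(=O)O1)[C@H]2CC35OCCO5
F2 | step 4 | 19,2-iodolactone epoxy alcohol | O1[C@H]2C[C@@H](O4)[C@H](I)[C@@](C)(C4=O)[C@@]12CCO
F3 | step 4 | 19,2-iodolactone epoxy silyl ether | O1[C@H]2C[C@@H](O4)[C@H](I)[C@@](C)(C4=O)[C@@]12CCO[Si](C)(C)C(C)(C)C
F4 | step 4 | locked C10 ketone (iodolactone, silyl ether) | O=C1C[C@@H](O2)[C@H](I)[C@@](C)(C2=O)[C@H]1CCO[Si](C)(C)C(C)(C)C
F5 | step 4 | locked ethynyl carbinol | C#C[C@]1(O)C[C@@H](O2)[C@H](I)[C@@](C)(C2=O)[C@H]1CCO[Si](C)(C)C(C)(C)C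
F6 | step 4 | tert-butyldimethylsilyl ether of 6 | C#C[C@@]12CC=C[C@@](C)(C(=O)O1)[C@H]2CCO[Si](C)(C)C(C)(C)C
F7 | step 2 | 2-(2-hydroxyethyl)benzamide of (R)-2-(methoxymethyl)pyrrolidine | OCCc1ccccc1C(=O)N1CCC[C@@H]1COC
F8 | step 2 | silyl ether of the hydroxy amide | CC(C)(C)[Si](C)(C)OCCc1ccccc1C(=O)N1CCC[C@@H]1COC
F9 | step 2 | Birch reduction–methylation product (diene amide) | C1=CCC=C(CCO[Si](C)(C)C(C)(C)C)[C@]1(C)C(=O)N1CCC[C@@H]1COC
F10 | step 2 | single enantiomer of δ-lactone diene 2 | C1C=C[C@@](C)(C(=O)OCC2)C2=C1
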